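Locants: cyclohexene ring C5–C10 (C5=C10, CH3 on C10, side chain C4H(CH3)–C3–C2–C1–O on C5, acyloxy on C6); γ-lactone ring O–C8–C7–C11–C12 cis-fused at C7–C8; exo-methylene C13 on C11.
Enabling feature: the fully substituted ring alkene C5=C10 lies next to methine C4, whose methyl is a hydrogenated methylene. C10(CH3)=C5–C4(=CH2) is the 2-methyl-1-(alk-1-en-2-yl)cyclohexene pattern that a C5≡C4 alkyne and a C10 methallyl alkene give in one enyne metathesis.
Retrosynthetic cuts, in order: both isobutyrate O–acyl bonds, C11=C13, the two C–H bonds across C4=CH2, then C5=C10 together with C4=CH2 (key step), the lactone O–C12 bond, C8–C9, C6–C7.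
Forward: the chain is joined at C6–C7 (aldol of a succinate imide with a C1–C6 ynal), then at C8–C9 (methallylboration); the lactone ring closes first and the cyclohexene ring second.
Stereochemistry: C6 and C7 come from (S)-4-benzyloxazolidinone in a syn-aldol, C8 from a pinene-derived methallylborane, C4 from a chiral iridium hydrogenation catalyst. C6 is never a ketone, so no epimerisable, eliminable β-acyloxy ketone appears.

Key step: step 10

Assumption: the sense of induction of the iridium catalyst on the metathesis diene cannot be read safely from simple model alkenes. The (S)-ligand is written; its commercial antipode takes its place if a pilot reduction shows that it leads to the 4R epimer.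
Abbreviations: TBS = tert-butyldimethylsilyl; Ipc = isopinocampheyl; H2IMes = 1,3-dimesitylimidazolidin-2-ylidene; tBu-PHOX = 4-tert-butyl-2-[2-(diphenylphosphino)phenyl]-4,5-dihydrooxazole.

Step 1
Reactants: 1 pent-4-yn-1-ol
Product: 2 tert-butyl(dimethyl)(pent-4-yn-1-yloxy)silane
Conditions: TBSCl, imidazole, CH2Cl2, 0 °C to rt
Reagents that add atoms: tert-butyldimethylsilyl chloride, CC(C)(C)[Si](C)(C)Cl
Why: Routine imidazole-promoted silylation of a primary alcohol; the terminal alkyne is inert and the silyl ether tolerates the later organolithium, boron, oxidation and metathesis chemistry.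

Step 2
Reactants: 2 tert-butyl(dimethyl)(pent-4-yn-1-yloxy)silane
Product: 5 6-(TBSO)hex-2-ynal, via lithium acetylide 3 (not isolated), via lithium hemiaminal alkoxide 4 (not isolated)
Conditions: n-BuLi, THF, −78 °C; DMF, −78 to 0 °C; poured into cold aq. KH2PO4/MTBE
Reagents that add atoms: N,N-dimethylformamide, CN(C)C=O
Why: Formylation of a lithium acetylide with DMF, with inverse quench into phosphate buffer so that the liberated dimethylamine cannot add to the ynal; the formyl carbon becomes C6.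

Step 3
Reactants: 6 4-tert-butoxy-4-oxobutanoic acid (mono-tert-butyl succinate); 7 (4S)-4-benzyl-1,3-oxazolidin-2-one
Product: 9 tert-butyl 4-[(4S)-4-benzyl-2-oxo-1,3-oxazolidin-3-yl]-4-oxobutanoate, via mixed pivalic anhydride 8 (not isolated)
Conditions: t-BuCOCl, Et3N, THF, −20 °C; then LiCl, 7, −20 °C to rt
Reagents that add atoms: none
Why: N-acylation of an Evans oxazolidinone through a mixed anhydride with LiCl activation; attack occurs at the unhindered succinyl carbonyl, no strong base is needed and the tert-butyl ester is untouched.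

Step 4
Reactants: 9 tert-butyl 4-[(4S)-4-benzyl-2-oxo-1,3-oxazolidin-3-yl]-4-oxobutanoate; 5 6-(TBSO)hex-2-ynal
Product: 12 tert-butyl (3S,4S)-3-{[(4S)-4-benzyl-2-oxo-1,3-oxazolidin-3-yl]carbonyl}-4-hydroxy-9-(TBSO)non-5-ynoate, via Z-dibutylboron enolate 10 (not isolated), via dibutylboron aldolate 11 (not isolated)
Conditions: Bu2BOTf, iPr2NEt, CH2Cl2, −78 to 0 °C; 5, −78 to 0 °C; pH 7 buffer, MeOH, 30% H2O2, 0 °C
Reagents that add atoms: none
Why: Evans syn-aldol reaction in which soft enolisation touches only the imide and gives the Z-boron enolate, and the chair Zimmerman–Traxler transition state, with the benzyl group shielding one enolate face, forms C6–C7 and sets C6 and C7 together in the syn sense; the non-enolisable ynal is a good acceptor and the bulky tert-butyl ester keeps the new hydroxyl from lactonising.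

Step 5
Reactants: 12 tert-butyl (3S,4S)-3-{[(4S)-4-benzyl-2-oxo-1,3-oxazolidin-3-yl]carbonyl}-4-hydroxy-9-(TBSO)non-5-ynoate
Product: 13 tert-butyl (3S,4S)-3-{[(4S)-4-benzyl-2-oxo-1,3-oxazolidin-3-yl]carbonyl}-4,9-bis(TBSO)non-5-ynoate
Conditions: TBSOTf (1.1 equiv), 2,6-lutidine, CH2Cl2, −78 to −20 °C
Reagents that add atoms: tert-butyldimethylsilyl trifluoromethanesulfonate, CC(C)(C)[Si](C)(C)OS(=O)(=O)C(F)(F)F
Why: Silyl triflate silylation of a secondary propargylic alcohol, where low temperature and only a slight excess spare the tert-butyl ester and the hindered base avoids retro-aldol cleavage.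

Step 6
Reactants: 13 tert-butyl (3S,4S)-3-{[(4S)-4-benzyl-2-oxo-1,3-oxazolidin-3-yl]carbonyl}-4,9-bis(TBSO)non-5-ynoate
Product: 14 tert-butyl (3R,4S)-4,9-bis(TBSO)-3-(hydroxymethyl)non-5-ynoate
Conditions: LiBH4, THF, 0 °C to rt
Reagents that add atoms: none
Why: Reductive removal of the Evans auxiliary; LiBH4 reduces the activated imide carbonyl (C8) but not a tert-butyl ester, an internal alkyne or silyl ethers, and the γ-hydroxy tert-butyl ester is slow enough to lactonise that it can be isolated (the descriptor at C7 changes by priority only).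

Step 7
Reactants: 14 tert-butyl (3R,4S)-4,9-bis(TBSO)-3-(hydroxymethyl)non-5-ynoate
Product: 15 tert-butyl (3S,4S)-4,9-bis(TBSO)-3-formylnon-5-ynoate
Conditions: Dess–Martin periodinane, CH2Cl2, 0 °C to rt
Reagents that add atoms: none
Why: Dess–Martin oxidation stops at the aldehyde under near-neutral conditions, so C7 should not epimerise and the β-silyloxy group should not eliminate; the aldehyde is used at once.

Step 8
Reactants: 15 tert-butyl (3S,4S)-4,9-bis(TBSO)-3-formylnon-5-ynoate; 16 2-methylallylmagnesium chloride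
Product: 19 tert-butyl (3R,4S)-4,9-bis(TBSO)-3-[(1R)-1-hydroxy-3-methylbut-3-en-1-yl]non-5-ynoate, via B-methallyldiisopinocampheylborane 17 (not isolated), via diisopinocampheylborinate 18 (not isolated)
Conditions: (+)-Ipc2BOMe, 16, Et2O, −78 °C to rt; 15, Et2O, −78 °C; then 3 M NaOH, 30% H2O2, 0 °C to rt
Reagents that add atoms: none
Why: Brown asymmetric methallylboration in which the borane carrying Ipc groups from (−)-α-pinene transfers the methallyl unit through a chair transition state to the Re face of the aldehyde, forming C8–C9 and setting 8R (7,8-anti, 6,8-anti) under reagent control; no isomerisation-prone β,γ-unsaturated aldehyde is needed.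

Step 9
Reactants: 19 tert-butyl (3R,4S)-4,9-bis(TBSO)-3-[(1R)-1-hydroxy-3-methylbut-3-en-1-yl]non-5-ynoate
Product: 20 (4R,5R)-4-[(1S)-1,6-bis(TBSO)hex-2-yn-1-yl]-5-(2-methylprop-2-en-1-yl)oxolan-2-one (cis-lactone enyne)
Conditions: camphor-10-sulfonic acid (10 mol %), 4 Å molecular sieves, toluene, 60 °C
Reagents that add atoms: none
Why: Acid-catalysed lactonisation of a γ-hydroxy tert-butyl ester (intramolecular transesterification, five-membered ring) under anhydrous, nucleophile-free conditions that leave both silyl ethers and the 1,1-disubstituted alkene alone; no stereocentre is touched, and the 7,8-anti array becomes the cis-4,5-disubstituted lactone.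

Step 10
Reactants: 20 (4R,5R)-4-[(1S)-1,6-bis(TBSO)hex-2-yn-1-yl]-5-(2-methylprop-2-en-1-yl)oxolan-2-one
Product: 21 (3aR,4S,7aR)-4-(TBSO)-5-[5-(TBSO)pent-1-en-2-yl]-6-methyl-3a,4,7,7a-tetrahydro-1-benzofuran-2(3H)-one (bicyclic lactone 1,3-diene)
Conditions: RuCl2(H2IMes)(PCy3)(=CHPh) (second-generation Grubbs catalyst, 10 mol % in two portions), ethylene (1 atm), toluene (5 mM), 80 °C
Reagents that add atoms: none
Why: The ruthenium methylidene, kept available by the ethylene atmosphere, adds across C5≡C4 with its carbon on the less hindered C4 and the metal on C5, and opening of the ruthenacyclobutene gives a C5 vinylcarbene that already carries C4=CH2. This carbene undergoes [2+2] cycloaddition and cycloreversion with the methallyl C10=CH2, which forms C5=C10 and returns the methylidene, so the reaction is a net isomerisation. The closest known reaction type is ring-closing enyne metathesis of 1,7-enynes to 1-alkenylcyclohexenes with N-heterocyclic-carbene ruthenium catalysts, which includes internal alkynes and 1,1-disubstituted alkenes, although a tetrasubstituted ring alkene is at the hard end of that scope. The six-membered carbocycle closes in the exo mode (only C5 of the alkyne becomes a ring atom), and no stereocentre is made or disturbed. The step needs exo rather than seven-membered endo closure and cyclisation rather than oligomerisation: the steric contrast between the branched, silyloxy-bearing C6 and the primary C3 steers the metal to C5, the cis arrangement of the two arms on the lactone holds C5 near C10, and high dilution suppresses intermolecular events. The lactone carries no exo-methylene at this stage, so it offers the catalyst no competing alkene.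

Step 11
Reactants: 21 (3aR,4S,7aR)-4-(TBSO)-5-[5-(TBSO)pent-1-en-2-yl]-6-methyl-3a,4,7,7a-tetrahydro-1-benzofuran-2(3H)-one
Product: 22 (3aR,4S,7aR)-4-(TBSO)-5-[(2S)-5-(TBSO)pentan-2-yl]-6-methyl-3a,4,7,7a-tetrahydro-1-benzofuran-2(3H)-one
Conditions: [Ir(cod)((S)-tBu-PHOX)][B(C6H3-3,5-(CF3)2)4] (2 mol %), H2 (1 bar), CH2Cl2, 0 °C to rt
Reagents that add atoms: none
Why: Asymmetric hydrogenation of an unfunctionalised 1,1-disubstituted alkene with a cationic iridium P,N catalyst: the terminal methylene should react far faster than the tetrasubstituted C5=C10, which is twisted out of conjugation, and the ligand sets 4S by distinguishing the bulky, aryl-like cyclohexenyl group from the linear C3 chain; low hydrogen pressure is chosen because terminal alkenes respond best to it.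

Step 12
Reactants: 22 (3aR,4S,7aR)-4-(TBSO)-5-[(2S)-5-(TBSO)pentan-2-yl]-6-methyl-3a,4,7,7a-tetrahydro-1-benzofuran-2(3H)-one
Product: 24 (3aR,4S,7aR)-3-[(dimethylamino)methyl]-4-(TBSO)-5-[(2S)-5-(TBSO)pentan-2-yl]-6-methyl-3a,4,7,7a-tetrahydro-1-benzofuran-2(3H)-one (C11 epimers, inconsequential), via lithium enolate 23 (not isolated)
Conditions: LiN(iPr)2, THF, −78 °C; Me2N=CH2 I (Eschenmoser's salt), −78 °C to rt
Reagents that add atoms: N,N-dimethylmethyleneiminium iodide, C[N+](C)=C.[I-]
Why: Mannich aminomethylation of a lactone enolate; C11–H is the only acidic site, C7 carries no leaving group for β-elimination, and the new C11 centre is erased in the next step.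

Step 13
Reactants: 24 (3aR,4S,7aR)-3-[(dimethylamino)methyl]-4-(TBSO)-5-[(2S)-5-(TBSO)pentan-2-yl]-6-methyl-3a,4,7,7a-tetrahydro-1-benzofuran-2(3H)-one
Product: 26 (3aR,4S,7aR)-4-(TBSO)-5-[(2S)-5-(TBSO)pentan-2-yl]-6-methyl-3-methylidene-3a,4,7,7a-tetrahydro-1-benzofuran-2(3H)-one, via trimethylammonium iodide 25 (not isolated)
Conditions: MeI, MeOH, rt; evaporate; aq. NaHCO3, CH2Cl2, rt
Reagents that add atoms: none
Why: Quaternisation followed by mild base-induced β-elimination of trimethylamine, the standard α-methylenation of γ-butyrolactones, installs C11=C13 only after metathesis and hydrogenation are finished.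

Step 14
Reactants: 26 (3aR,4S,7aR)-4-(TBSO)-5-[(2S)-5-(TBSO)pentan-2-yl]-6-methyl-3-methylidene-3a,4,7,7a-tetrahydro-1-benzofuran-2(3H)-one
Product: 27 (3aS,4S,7aR)-4-hydroxy-5-[(2S)-5-hydroxypentan-2-yl]-6-methyl-3-methylidene-3a,4,7,7a-tetrahydro-1-benzofuran-2(3H)-one
Conditions: HF·pyridine, pyridine, THF, 0 °C to rt
Reagents that add atoms: none
Why: Fluoride-mediated desilylation in a pyridine-buffered, non-basic medium removes both silyl ethers while avoiding alkoxide-driven translactonisation to C6–O or conjugate addition to the methylene lactone, and it is mild enough for the allylic C6 alcohol (the 3a descriptor changes by priority only).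

Step 15
Reactants: 27 (3aS,4S,7aR)-4-hydroxy-5-[(2S)-5-hydroxypentan-2-yl]-6-methyl-3-methylidene-3a,4,7,7a-tetrahydro-1-benzofuran-2(3H)-one
Product: 28 (3aR,4S,7aR)-6-methyl-3-methylidene-5-[(2S)-5-(2-methylpropanoyloxy)pentan-2-yl]-2-oxo-2,3,3a,4,7,7a-hexahydro-1-benzofuran-4-yl 2-methylpropanoate (CNP0509808.1)
Conditions: (iPrCO)2O, Et3N, DMAP (cat.), CH2Cl2, 0 °C to rt
Reagents that add atoms: 2-methylpropanoic anhydride, CC(C)C(=O)OC(=O)C(C)C
Why: DMAP-catalysed acylation esterifies the primary C1 and the secondary allylic C6 hydroxyl in one operation with retention at C6, a transformation routine for hydroxylated α-methylene lactones.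

Compound list
1 | pent-4-yn-1-ol | C#CCCCO | starting material
2 | tert-butyl(dimethyl)(pent-4-yn-1-yloxy)silane | C#CCCCO[Si](C)(C)C(C)(C)C | intermediate
3 | lithium acetylide of 2 | [Li]C#CCCCO[Si](C)(C)C(C)(C)C | intermediate
4 | lithium hemiaminal alkoxide (DMF adduct of 3) | [Li]OC(N(C)C)C#CCCCO[Si](C)(C)C(C)(C)C | intermediate
5 | 6-(TBSO)hex-2-ynal | O=CC#CCCCO[Si](C)(C)C(C)(C)C | intermediate
6 | 4-tert-butoxy-4-oxobutanoic acid | OC(=O)CCC(=O)OC(C)(C)C | starting material
7 | (4S)-4-benzyl-1,3-oxazolidin-2-one | O=C1N[C@@H](Cc2ccccc2)CO1 | starting material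
8 | 4-tert-butoxy-4-oxobutanoic pivalic anhydride | CC(C)(C)C(=O)OC(=O)CCC(=O)OC(C)(C)C | intermediate
9 | tert-butyl 4-[(4S)-4-benzyl-2-oxo-1,3-oxazolidin-3-yl]-4-oxobutanoate | O=C1OC[C@H](Cc2ccccc2)N1C(=O)CCC(=O)OC(C)(C)C | intermediate
10 | (Z)-dibutylboron enolate of 9 | CCCCB(CCCC)O/C(=C\CC(=O)OC(C)(C)C)N1[C@@H](Cc2ccccc2)COC1=O | intermediate
11 | dibutylboron aldolate of 12 | O=C1OC[C@H](Cc2ccccc2)N1C(=O)[C@@H](CC(=O)OC(C)(C)C)[C@H](OB(CCCC)CCCC)C#CCCCO[Si](C)(C)C(C)(C)C | intermediate
12 | tert-butyl (3S,4S)-3-{[(4S)-4-benzyl-2-oxo-1,3-oxazolidin-3-yl]carbonyl}-4-hydroxy-9-(TBSO)non-5-ynoate | O=C1OC[C@H](Cc2ccccc2)N1C(=O)[C@@H](CC(=O)OC(C)(C)C)[C@H](O)C#CCCCO[Si](C)(C)C(C)(C)C | intermediate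
13 | tert-butyl (3S,4S)-3-{[(4S)-4-benzyl-2-oxo-1,3-oxazolidin-3-yl]carbonyl}-4,9-bis(TBSO)non-5-ynoate | O=C1OC[C@H](Cc2ccccc2)N1C(=O)[C@@H](CC(=O)OC(C)(C)C)[C@H](O[Si](C)(C)C(C)(C)C)C#CCCCO[Si](C)(C)C(C)(C)C | intermediate
14 | tert-butyl (3R,4S)-4,9-bis(TBSO)-3-(hydroxymethyl)non-5-ynoate | OC[C@@H](CC(=O)OC(C)(C)C)[C@H](O[Si](C)(C)C(C)(C)C)C#CCCCO[Si](C)(C)C(C)(C)C | intermediate
15 | tert-butyl (3S,4S)-4,9-bis(TBSO)-3-formylnon-5-ynoate | O=C[C@@H](CC(=O)OC(C)(C)C)[C@H](O[Si](C)(C)C(C)(C)C)C#CCCCO[Si](C)(C)C(C)(C)C | intermediate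
16 | 2-methylallylmagnesium chloride | C=C(C)C[Mg]Cl | starting material
17 | (+)-B-(2-methylallyl)diisopinocampheylborane (Ipc from (−)-α-pinene) | C=C(C)CB([C@H]1C[C@H]2C[C@@H]([C@@H]1C)C2(C)C)[C@H]1C[C@H]2C[C@@H]([C@@H]1C)C2(C)C | intermediate
18 | diisopinocampheylborinate of 19 | C=C(C)C[C@@H](OB([C@H]1C[C@H]2C[C@@H]([C@@H]1C)C2(C)C)[C@H]1C[C@H]2C[C@@H]([C@@H]1C)C2(C)C)[C@@H](CC(=O)OC(C)(C)C)[C@H](O[Si](C)(C)C(C)(C)C)C#CCCCO[Si](C)(C)C(C)(C)C | intermediate
19 | tert-butyl (3R,4S)-4,9-bis(TBSO)-3-[(1R)-1-hydroxy-3-methylbut-3-en-1-yl]non-5-ynoate | C=C(C)C[C@@H](O)[C@@H](CC(=O)OC(C)(C)C)[C@H](O[Si](C)(C)C(C)(C)C)C#CCCCO[Si](C)(C)C(C)(C)C | intermediate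
20 | (4R,5R)-4-[(1S)-1,6-bis(TBSO)hex-2-yn-1-yl]-5-(2-methylprop-2-en-1-yl)oxolan-2-one | C1C(=O)O[C@H](CC(C)=C)[C@@H]1[C@H](O[Si](C)(C)C(C)(C)C)C#CCCCO[Si](C)(C)C(C)(C)C | intermediate
21 | (3aR,4S,7aR)-4-(TBSO)-5-[5-(TBSO)pent-1-en-2-yl]-6-methyl-3a,4,7,7a-tetrahydro-1-benzofuran-2(3H)-one | C1C(=O)O[C@@H]2CC(C)=C(C(=C)CCCO[Si](C)(C)C(C)(C)C)[C@@H](O[Si](C)(C)C(C)(C)C)[C@H]12 | intermediate
22 | (3aR,4S,7aR)-4-(TBSO)-5-[(2S)-5-(TBSO)pentan-2-yl]-6-methyl-3a,4,7,7a-tetrahydro-1-benzofuran-2(3H)-one | C1C(=O)O[C@@H]2CC(C)=C([C@@H](C)CCCO[Si](C)(C)C(C)(C)C)[C@@H](O[Si](C)(C)C(C)(C)C)[C@H]12 | intermediate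
23 | lithium enolate of 22 | C1=C(O[Li])O[C@@H]2CC(C)=C([C@@H](C)CCCO[Si](C)(C)C(C)(C)C)[C@@H](O[Si](C)(C)C(C)(C)C)[C@H]12 | intermediate
24 | 3-[(dimethylamino)methyl] derivative of 22 (C11 epimers) | CN(C)CC1C(=O)O[C@@H]2CC(C)=C([C@@H](C)CCCO[Si](C)(C)C(C)(C)C)[C@@H](O[Si](C)(C)C(C)(C)C)[C@H]12 | intermediate
25 | trimethylammonium iodide of 24 | C[N+](C)(C)CC1C(=O)O[C@@H]2CC(C)=C([C@@H](C)CCCO[Si](C)(C)C(C)(C)C)[C@@H](O[Si](C)(C)C(C)(C)C)[C@H]12.[I-] | intermediate
26 | (3aR,4S,7aR)-4-(TBSO)-5-[(2S)-5-(TBSO)pentan-2-yl]-6-methyl-3-methylidene-3a,4,7,7a-tetrahydro-1-benzofuran-2(3H)-one | C=C1C(=O)O[C@@H]2CC(C)=C([C@@H](C)CCCO[Si](C)(C)C(C)(C)C)[C@@H](O[Si](C)(C)C(C)(C)C)[C@H]12 | intermediate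
27 | (3aS,4S,7aR)-4-hydroxy-5-[(2S)-5-hydroxypentan-2-yl]-6-methyl-3-methylidene-3a,4,7,7a-tetrahydro-1-benzofuran-2(3H)-one | C=C1C(=O)O[C@@H]2CC(C)=C([C@@H](C)CCCO)[C@@H](O)[C@H]12 | intermediate
28 | (3aR,4S,7aR)-6-methyl-3-methylidene-5-[(2S)-5-(2-methylpropanoyloxy)pentan-2-yl]-2-oxo-2,3,3a,4,7,7a-hexahydro-1-benzofuran-4-yl 2-methylpropanoate | C=C1C(=O)O[C@@H]2CC(C)=C([C@@H](C)CCCOC(=O)C(C)C)[C@@H](OC(=O)C(C)C)[C@H]12 | target

Total step count: 15. Longest linear sequence: 14 steps (from 1 through steps 1, 2 and 4–15).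

Steps most likely to fail

Step 10 (ring-closing enyne metathesis). The crowded C5 vinylcarbene may turn over slowly. Capture by ethylene, methylidene addition in the reverse sense (leading to seven-membered endo closure) and thermal catalyst decay could then compete with closure of the tetrasubstituted alkene.
The fallback sets out from 20 and returns at 21, and it separates methylene transfer from ring closure. Enyne 20 is first subjected to intermolecular alkyne–ethylene cross-metathesis with RuCl2(H2IMes)(PCy3)(=CHPh) under ethylene in CH2Cl2 at rt. This reaction is indifferent to alkyne regiochemistry, and it gives the 2,3-dimethylidene triene lactone F1. After isolation, an ordinary diene ring-closing metathesis joins C5=CH2 and C10=CH2. It uses the sterically reduced catalyst RuCl2[1,3-bis(2-methylphenyl)imidazolidin-2-ylidene](=CH-C6H4-2-OiPr) in refluxing toluene under an argon sparge. This catalyst class was developed for tetrasubstituted alkenes, and six-membered closure is favoured over the seven-membered alternative through C4=CH2.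

Step 11 (asymmetric hydrogenation). Facial selectivity at C4 may be poor if the ligand and the resident stereocentres oppose each other. Iridium hydride species may also move the terminal alkene into the chain before reduction.
The fallback sets out from 21 and returns at 22, and it replaces purely steric recognition by a coordinating group. The primary silyl ether is removed selectively (HF·pyridine, pyridine, THF, 0 °C) to give the primary alcohol diene F2. Oxidation with TEMPO/PhI(OAc)2 in MeCN–H2O gives the 4-substituted pent-4-enoic acid F3. Carboxy-directed asymmetric hydrogenation follows, with [Ir(cod)(SIPHOX)][B(C6H3-3,5-(CF3)2)4] under H2 (6 bar) with Et3N in MeOH (SIPHOX = 7-[bis(3,5-di-tert-butylphenyl)phosphino]-7'-(4,5-dihydrooxazol-2-yl)-1,1'-spirobiindane). This known reaction type for 4-alkylpent-4-enoic acids gives the (4S)-pentanoic acid F4. Reduction with BH3·SMe2 (THF, 0 °C), selective for the acid over the lactone, gives the primary alcohol F5. Silylation with TBSCl and imidazole then regenerates 22.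

Step 8 (methallylboration). The reagent works against the Felkin preference of the α-branched aldehyde, so facial selectivity at C8 may erode.
The fallback sets out from 15 and returns at 19, and it uses the substrate bias followed by inversion. The antipodal borane, made from (−)-Ipc2BOMe and 16, adds in the matched sense to give the 8-epi homoallylic alcohol F6. Mitsunobu inversion (4-nitrobenzoic acid, PPh3, DIAD, toluene, 0 °C to rt) gives the (8R)-4-nitrobenzoate F7. Methanolysis (K2CO3, MeOH, 0 °C) then releases 19; any part of it that already closes to 20 is carried forward as such.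

Further compounds
F1 | step 10 | (4R,5R)-4-[(1S)-1,6-bis(TBSO)-2,3-dimethylidenehexyl]-5-(2-methylprop-2-en-1-yl)oxolan-2-one | C1C(=O)O[C@H](CC(C)=C)[C@@H]1[C@H](O[Si](C)(C)C(C)(C)C)C(=C)C(=C)CCCO[Si](C)(C)C(C)(C)C
F2 | step 11 | (3aR,4S,7aR)-4-(TBSO)-5-(5-hydroxypent-1-en-2-yl)-6-methyl-3a,4,7,7a-tetrahydro-1-benzofuran-2(3H)-one | C1C(=O)O[C@@H]2CC(C)=C(C(=C)CCCO)[C@@H](O[Si](C)(C)C(C)(C)C)[C@H]12
F3 | step 11 | 4-[(3aR,4S,7aR)-4-(TBSO)-6-methyl-2-oxo-2,3,3a,4,7,7a-hexahydro-1-benzofuran-5-yl]pent-4-enoic acid | C1C(=O)O[C@@H]2CC(C)=C(C(=C)CCC(=O)O)[C@@H](O[Si](C)(C)C(C)(C)C)[C@H]12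
F4 | step 11 | (4S)-4-[(3aR,4S,7aR)-4-(TBSO)-6-methyl-2-oxo-2,3,3a,4,7,7a-hexahydro-1-benzofuran-5-yl]pentanoic acid | C1C(=O)O[C@@H]2CC(C)=C([C@@H](C)CCC(=O)O)[C@@H](O[Si](C)(C)C(C)(C)C)[C@H]12
F5 | step 11 | (3aR,4S,7aR)-4-(TBSO)-5-[(2S)-5-hydroxypentan-2-yl]-6-methyl-3a,4,7,7a-tetrahydro-1-benzofuran-2(3H)-one | C1C(=O)O[C@@H]2CC(C)=C([C@@H](C)CCCO)[C@@H](O[Si](C)(C)C(C)(C)C)[C@H]12
F6 | step 8 | tert-butyl (3R,4S)-4,9-bis(TBSO)-3-[(1S)-1-hydroxy-3-methylbut-3-en-1-yl]non-5-ynoate | C=C(C)C[C@H](O)[C@@H](CC(=O)OC(C)(C)C)[C@H](O[Si](C)(C)C(C)(C)C)C#CCCCO[Si](C)(C)C(C)(C)C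
F7 | step 8 | tert-butyl (3R,4S)-4,9-bis(TBSO)-3-[(1R)-3-methyl-1-(4-nitrobenzoyloxy)but-3-en-1-yl]non-5-ynoate | C=C(C)C[C@@H](OC(=O)c1ccc(cc1)[N+](=O)[O-])[C@@H](CC(=O)OC(C)(C)C)[C@H](O[Si](C)(C)C(C)(C)C)C#CCCCO[Si](C)(C)C(C)(C)C
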